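The data come from a simulation with made-up constants; noise was put on by code.

1. The small charge, alpha at 0.30 M, gave me the pace of the step I cared about. I read the runs so: substrate and partner make intermediate, and second reagent turns intermediate into target.

| flask | substrate | partner | second reagent | remark | time |
|---|---|---|---|---|---|
| alpha | 0.30 M | 3 equiv | 1.1 equiv (in portions, 4) | run made earlier; portions every 40 min |  |
| zeta | 0.68 M | 3 equiv | 1.1 equiv (in portions, 4) | run made earlier; portions every 40 min |  |
| alder | 0.45 M | 3.00 equiv | 1.10 equiv | everything together at the start | 2.5 h |
| cedar | 0.45 M | 3.00 equiv | 1.10 equiv (in portions, 4) | the portions of second reagent follow each other after 40 min, the first at the start | 2.5 h |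

| run | time / min | intermediate / % | target / % |
|---|---|---|---|
| alpha | 20.0 | 43 | 3 |
| alpha | 40.0 | 60 | 11 |
| alpha | 60.0 | 58 | 20 |
| alpha | 80.0 | 58 | 30 |
| alpha | 90.0 | 53 | 34 |
| alpha | 120 | 44 | 46 |
| zeta | 8.00 | 42 | 2 |
| zeta | 25.0 | 68 | 13 |
| zeta | 40.0 | 72 | 20 |
| zeta | 60.0 | 59 | 36 |
| zeta | 90.0 | 45 | 50 |
| zeta | 120 | 36 | 57 |

(each reading ± 1.5 percentage points)

- the analysis behind the earlier runs scatters by 1.5 percentage points, standard deviation

- which one finishes higher in amount of intermediate, in percent of the substrate charged ("neither" within 2 percentage points) (alder / cedar / neither)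
- amount of intermediate at the end, in percent of the substrate charged, alder
- amount of intermediate at the end, in percent of the substrate charged, cedar

2. Between 40.0 min and 80.0 min, alpha held two portions, and target rose by 0.00475 min⁻¹ as a fraction of the charge. I counted one reagent per target, so free [second reagent] at 60.0 min was 0.105 M. Dividing that pace by [second reagent] and by intermediate, 58%, gave the clearing constant, 0.0780 M⁻¹ min⁻¹. This is a reading. Then 0.693 over kc[second reagent] is a clearing half-life, a pseudo-first-order view of one moment.

3. Zeta looked wrong. At 90.0 min it had received 82.5% of the substrate as reagent, but target stood at 50%. That tally leaves 0.221 M free, and kc then promises 0.00776 min⁻¹. Yet target rose more slowly than that, by 0.00233 min⁻¹.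

4. Turned round, that pace means [second reagent] near 0.0665 M. I took this to mean reagent has a second outlet besides net target, so the tally drifts as a run goes on.

5. My own reckoning compared the starts. Alder opens at 0.495 M, with a clearing half-life of 18.0 min. Cedar opens at 0.124 M, with 71.8 min. Alder clears sooner, so I expected cedar to finish higher.

6. The forecast gave cedar, with alder 25% and cedar 33%: “Alder keeps reagent high early, so conversion should be faster and intermediate lower”.

7. The flasks gave cedar as the higher, with alder 18.9% and cedar 26.7%.

    substrate + second reagent → side product (k = 5.17 × 10⁻⁵ M⁻¹ s⁻¹)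
    second reagent + target → over-reaction product A (k = 3.27 × 10⁻⁴ M⁻¹ s⁻¹)
    substrate + partner → intermediate (k = 6.58 × 10⁻⁴ M⁻¹ s⁻¹)
    second reagent + intermediate → target (k = 0.00151 M⁻¹ s⁻¹)
    target → over-reaction product B (k = 1.11 × 10⁻⁷ s⁻¹)

8. The way the reagent goes in is the main reason for the gap: with that difference taken away, alder given cedar's portions, alder's intermediate moves from 18.9% to 26.7%. At 2.50 h, alder's [second reagent] gives a clearing half-life of 185 min, longer than cedar's 77.9 min. By 0.500 h, alder had 43% of its turnover of intermediate into target behind it.

9. In a neighbour flask, alder's recipe with substrate at 0.11 M, the opening [second reagent] of 0.121 M gives a clearing half-life of 73.4 min, longer than alder's opening one. That flask ended with 37.9% intermediate and 36.4% target.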